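The substrate count is conserved: each unit charged stands as substrate, open intermediate, target or homo product, so the question is how it divides.

in all of them: substrate 0.50 M; partner 1.25 M; gas 160 mM (held); time 2.5 h

| flask | remark | temperature |
|---|---|---|
| alder | at 80 °C until 80 min, from then on at 105 °C |  |
| cedar |  | 80 °C |
| larch |  | 105 °C |

    open intermediate + second intermediate → target (k1 = 0.00172 L mol⁻¹ s⁻¹, Ea1 = 72.0 kJ mol⁻¹)
    2 open intermediate → homo product (k2 = 0.00291 L mol⁻¹ s⁻¹, Ea2 = 62.0 kJ mol⁻¹)
    substrate + reagent → open intermediate (k3 = 0.00721 L mol⁻¹ s⁻¹, Ea3 = 70.0 kJ mol⁻¹)
    reagent + partner → second intermediate (k4 = 0.00358 L mol⁻¹ s⁻¹, Ea4 = 71.0 kJ mol⁻¹)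
    gas ⇌ reagent, rate k5*(csat - [reagent]) (k5 = 0.0290 s⁻¹, csat = 160 mM)
    (constants at 80 °C)

- percentages count the substrate that a species holds: one homo product counts as two
- where a step has two of a species, its rate is k times that concentration squared, and two are used at each turn
- at the start none of reagent is dissolved
- the constants hold at 80 °C; other temperatures follow from the activation energies

1. the flask with the highest amount of target, in percent of the substrate charged ("all alike" if they lie within 1.5 percentage points) (alder / cedar / larch / all alike)
2. final target, as a percentage of the substrate charged, in alder
3. final target, as a percentage of the substrate charged, in cedar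
4. final target, as a percentage of the substrate charged, in larch

Two of us dispute how much reagent stands in solution while the substrate goes, since open intermediate is made in proportion to it. My colleague takes the saturation view: transfer from the gas turns over in 34.5 s, quicker than the substrate's half-time in cedar. So in that view reagent stands at 160 mM, and substrate halves in 0.167 h in cedar and 0.0345 h in larch.

I compare uptake with transfer. At full charges, the substrate and partner together take up reagent at 0.00808 s⁻¹ in cedar. In larch they take it up at 0.0396 s⁻¹, more than the transfer coefficient 0.0290 s⁻¹. With uptake reckoned at those full charges, inflow equals uptake at a reagent level of 0.125 M in cedar and 0.0677 M in larch.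

I put that one level in place of the reagent curve. Substrate then halves, pseudo-first-order, in 0.213 h in cedar and 0.0816 h in larch. This metered half-time, the natural log of two over the substrate step's constant times the metered level, is the quantity I carry.

Alder stands at 80 °C until its change of temperature, so with cedar's metered half-time I reckon 6.25 half-times passed by then, which by this estimate leaves 1.32 % of the substrate, hardly any. So I put alder with cedar.

For the split I use means as well. I take open intermediate as arriving at half its starting rate and as meeting a reckoned mean of 0.415 M of second intermediate in cedar and 0.421 M in larch. Balancing arrival against the cross and homo losses gives the cross step 45.8 % in cedar and 61.2 % in larch. At saturation the same reckoning gives 42.0 % in cedar and 46.7 % in larch. I commit to the metered figures, with larch ahead.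

For larch the forecast stands on the metered side, "the gas-transfer limit meters the open intermediate more slowly", with 56 % for alder, 56 % for cedar, 61 % for larch and larch ahead, its cedar figure above mine.

The flasks give 58.1 % in alder, 58.0 % in cedar and 63.6 % in larch, so larch leads, and my shares run low by 12 percentage points in cedar and 2.4 points in larch. Larch reaches half conversion at 0.0768 h, against my metered 0.0816 h and the saturation 0.0345 h. The saturation view fits later on: at 1.25 h reagent stands at 0.160 M in larch and 0.157 M in cedar. In cedar the metered half-time is 0.213 h, and half conversion is read at 0.212 h.

The numbers of this flask are invented; the rest is arithmetic.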